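In ring A (C1–C6) the spiro carbon C6 is bonded directly to C1, the carbon that bears the exocyclic CH2. The C1–C6 bond is therefore cut last, back to a 2-bromoallyl terminus and the C6=C7 alkene of a finished ring B.
Ring B is made first: Birch reduction of 4-methoxybenzyl alcohol, Sharpless epoxidation (sets C9), OH to Cl, epoxide-to-enone opening, reverse prenylation at C6 (brings in C5 and its two methyls), oxidative transposition, cis reduction, and a C8/C9 acetonide.
The chain is then grown: vinyl to aldehyde, catalyst-controlled α-bromination (C4), anti-selective 2-bromoallylation with 2,3-dibromopropene (C3), and silylation.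
Ring A is closed second by a 6-exo Heck spirocyclisation. β-Hydride loss from C8 leaves an enol acetonide (the masked C8 ketone), and aqueous HF releases the ketone, the tertiary alcohol and the C3 hydroxyl.

Key step: step 16

Remark: locants C1–C11 are those of the target named as (3S,4R,6R,9S)-4-bromo-9-(chloromethyl)-3,9-dihydroxy-5,5-dimethyl-1-methylidenespiro[5.5]undecan-8-one (ring A = C1–C6, ring B = C6–C11). The dienone bromine donor and both antipodes of the prolinol catalyst are taken as purchasable reagents.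

Step 1
Reactants: 1 4-methoxybenzyl alcohol
Product: 2 (4-methoxycyclohexa-1,4-dien-1-yl)methanol
Conditions: Li, NH3(l)/THF, t-BuOH, −78 → −33 °C
Reagents that add atoms: none
Why: Birch reduction leaves the two residual double bonds on the donor-substituted carbons, giving a 1,4-diene with an enol ether on one side and the allylic alcohol alkene on the other, and the benzylic C–O bond is kept because it is present as the lithium alkoxide.

Step 2
Reactants: 2 (4-methoxycyclohexa-1,4-dien-1-yl)methanol
Product: 3 [(1R,6R)-4-methoxy-7-oxabicyclo[4.1.0]hept-3-en-1-yl]methanol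
Conditions: Ti(OiPr)4 (10 mol %), D-(−)-diethyl tartrate (12 mol %), t-BuOOH (decane), 4 Å MS, CH2Cl2, −25 °C
Reagents that add atoms: tert-butyl hydroperoxide, CC(C)(C)OO
Why: Sharpless asymmetric epoxidation oxidises only the alkene held on titanium through the allylic alcohol, and the D-(−)-tartrate (mirror image of the L-(+)-ester that gives 2S epoxides) delivers oxygen to the face that makes the quaternary carbon R, the centre that becomes C9.

Step 3
Reactants: 3 [(1R,6R)-4-methoxy-7-oxabicyclo[4.1.0]hept-3-en-1-yl]methanol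
Product: 4 (1S,6R)-1-(chloromethyl)-4-methoxy-7-oxabicyclo[4.1.0]hept-3-ene
Conditions: PPh3, CCl4, NaHCO3, 65 °C
Reagents that add atoms: carbon tetrachloride, ClC(Cl)(Cl)Cl
Why: In the Appel reaction chloride displaces the primary alkoxyphosphonium group by SN2 under neutral conditions, so the epoxide, the enol ether and both stereocentres are untouched (the descriptor changes only because CH2Cl outranks the ring carbon).

Step 4
Reactants: 4 (1S,6R)-1-(chloromethyl)-4-methoxy-7-oxabicyclo[4.1.0]hept-3-ene
Product: 6 (4S)-4-(chloromethyl)-4-hydroxycyclohex-2-en-1-one, via epoxy ketone 5 (not isolated)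
Conditions: (CO2H)2 (10 mol %), THF/H2O, 0 °C; then Et3N, rt
Reagents that add atoms: water, O
Why: Mild enol ether hydrolysis unmasks a β,γ-epoxy ketone that the amine opens by E1cB elimination, which breaks only the secondary C–O bond and so carries the quaternary configuration into the tertiary alcohol.

Step 5
Reactants: 6 (4S)-4-(chloromethyl)-4-hydroxycyclohex-2-en-1-one
Product: 7 (4S)-4-(chloromethyl)-4-[(triethylsilyl)oxy]cyclohex-2-en-1-one
Conditions: TESOTf, 2,6-lutidine, CH2Cl2, −78 → 0 °C
Reagents that add atoms: triethylsilyl trifluoromethanesulfonate, CC[Si](CC)(CC)OS(=O)(=O)C(F)(F)F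
Why: O-Silylation with a silyl triflate and a hindered pyridine base caps the tertiary alcohol faster than the enone is enolised at low temperature, masking the hydroxyl for the Grignard and chromium steps.

Step 6
Reactants: 7 (4S)-4-(chloromethyl)-4-[(triethylsilyl)oxy]cyclohex-2-en-1-one; 8 1-chloro-3-methylbut-2-ene (prenyl chloride)
Product: 10 (1RS,4S)-4-(chloromethyl)-1-(2-methylbut-3-en-2-yl)-4-[(triethylsilyl)oxy]cyclohex-2-en-1-ol, via prenylmagnesium chloride 9 (not isolated)
Conditions: 8, Mg turnings, THF, 0 °C; then 7, −78 °C; H2O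
Reagents that add atoms: none
Why: In this allylic Grignard addition the prenyl reagent attacks the enone carbonyl 1,2 through a six-membered SE2′ transition state and bonds at its tertiary γ-carbon, which builds the C5 gem-dimethyl quaternary carbon next to C6, and the new carbinol centre is erased in step 7 and needs no control.

Step 7
Reactants: 10 (1RS,4S)-4-(chloromethyl)-1-(2-methylbut-3-en-2-yl)-4-[(triethylsilyl)oxy]cyclohex-2-en-1-ol
Product: 11 (6S)-6-(chloromethyl)-3-(2-methylbut-3-en-2-yl)-6-[(triethylsilyl)oxy]cyclohex-2-en-1-one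
Conditions: pyridinium chlorochromate, C5H5NH[CrO3Cl], 4 Å MS, CH2Cl2, rt
Reagents that add atoms: pyridinium chlorochromate, [O-][Cr](=O)(=O)Cl.c1cc[nH+]cc1
Why: In the Babler–Dauben oxidative transposition the tertiary allylic chromate ester shifts [3,3] to the secondary position and is oxidised there, which moves oxygen to C8 and the alkene to C6=C7.

Step 8
Reactants: 11 (6S)-6-(chloromethyl)-3-(2-methylbut-3-en-2-yl)-6-[(triethylsilyl)oxy]cyclohex-2-en-1-one
Product: 12 (1R,6S)-6-(chloromethyl)-3-(2-methylbut-3-en-2-yl)-6-[(triethylsilyl)oxy]cyclohex-2-en-1-ol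
Conditions: NaBH4, CeCl3·7H2O, MeOH, −78 °C
Reagents that add atoms: none
Why: Luche reduction is 1,2-selective, and hydride adds axially and anti to the pseudo-axial C9–O bond (polar Felkin–Anh), so the new C8 hydroxyl should come out cis to the silyloxy group.

Step 9
Reactants: 12 (1R,6S)-6-(chloromethyl)-3-(2-methylbut-3-en-2-yl)-6-[(triethylsilyl)oxy]cyclohex-2-en-1-ol
Product: 13 (1S,2R)-1-(chloromethyl)-4-(2-methylbut-3-en-2-yl)cyclohex-3-ene-1,2-diol
Conditions: HF·pyridine, pyridine, THF, 0 °C
Reagents that add atoms: none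
Why: Fluoride-driven desilylation in a buffered acidic medium frees the tertiary alcohol without forming the alkoxide that could close onto the CH2Cl group.

Step 10
Reactants: 13 (1S,2R)-1-(chloromethyl)-4-(2-methylbut-3-en-2-yl)cyclohex-3-ene-1,2-diol
Product: 14 (3aR,7aS)-7a-(chloromethyl)-2,2-dimethyl-5-(2-methylbut-3-en-2-yl)-3a,6,7,7a-tetrahydro-1,3-benzodioxole
Conditions: Me2C(OMe)2, PPTS (cat.), CH2Cl2, rt
Reagents that add atoms: 2,2-dimethoxypropane, COC(C)(C)OC
Why: Acid-catalysed transketalisation closes the dioxolane readily only on a cis-1,2-diol of the cyclohexene, so the step also filters out any trans isomer left from step 8.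

Step 11
Reactants: 14 (3aR,7aS)-7a-(chloromethyl)-2,2-dimethyl-5-(2-methylbut-3-en-2-yl)-3a,6,7,7a-tetrahydro-1,3-benzodioxole
Product: 16 3-[(3aR,7aS)-7a-(chloromethyl)-2,2-dimethyl-3a,6,7,7a-tetrahydro-1,3-benzodioxol-5-yl]-3-methylbutan-1-ol, via B-alkyl-9-BBN 15 (not isolated)
Conditions: 9-BBN-H, THF, 0 °C → rt; then NaOH, H2O2, 0 °C
Reagents that add atoms: 9-borabicyclo[3.3.1]nonane, B1C2CCCC1CCC2 (its atoms stay only in 15); hydrogen peroxide, OO
Why: In the Brown hydroboration–oxidation the bulky borane adds anti-Markovnikov to the monosubstituted vinyl group and ignores the hindered trisubstituted ring alkene.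

Step 12
Reactants: 16 3-[(3aR,7aS)-7a-(chloromethyl)-2,2-dimethyl-3a,6,7,7a-tetrahydro-1,3-benzodioxol-5-yl]-3-methylbutan-1-ol
Product: 17 3-[(3aR,7aS)-7a-(chloromethyl)-2,2-dimethyl-3a,6,7,7a-tetrahydro-1,3-benzodioxol-5-yl]-3-methylbutanal
Conditions: Dess–Martin periodinane, CH2Cl2, 0 °C → rt
Reagents that add atoms: none
Why: Dess–Martin oxidation stops at the aldehyde under nearly neutral conditions that the acetonide and the alkyl chloride tolerate.

Step 13
Reactants: 17 3-[(3aR,7aS)-7a-(chloromethyl)-2,2-dimethyl-3a,6,7,7a-tetrahydro-1,3-benzodioxol-5-yl]-3-methylbutanal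
Product: 18 (2R)-2-bromo-3-[(3aR,7aS)-7a-(chloromethyl)-2,2-dimethyl-3a,6,7,7a-tetrahydro-1,3-benzodioxol-5-yl]-3-methylbutanal
Conditions: (R)-2-{bis[3,5-bis(trifluoromethyl)phenyl][(trimethylsilyl)oxy]methyl}pyrrolidine (20 mol %), PhCO2H (20 mol %), 4,4-dibromo-2,6-di-tert-butylcyclohexa-2,5-dienone, CH2Cl2/pentane, −40 °C; cold short silica plug, used at once
Reagents that add atoms: 4,4-dibromo-2,6-di-tert-butylcyclohexa-2,5-dienone, CC(C)(C)C1=CC(Br)(Br)C=C(C(C)(C)C)C1=O
Why: In this organocatalytic enantioselective α-bromination (enamine catalysis) the E-enamine of the R-configured catalyst is shielded on one face, so Br+ from the mild dienone donor arrives on the other and sets C4 as R under catalyst control, while the adjacent quaternary carbon slows epimerisation.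

Step 14
Reactants: 18 (2R)-2-bromo-3-[(3aR,7aS)-7a-(chloromethyl)-2,2-dimethyl-3a,6,7,7a-tetrahydro-1,3-benzodioxol-5-yl]-3-methylbutanal; 19 2,3-dibromopropene
Product: 21 (4S,5R)-2,5-dibromo-6-[(3aR,7aS)-7a-(chloromethyl)-2,2-dimethyl-3a,6,7,7a-tetrahydro-1,3-benzodioxol-5-yl]-6-methylhept-1-en-4-ol, via (2-bromoallyl)indium dibromide 20 (not isolated)
Conditions: 19 (excess), In powder, THF, 0 °C → rt until the metal is consumed; then 18, −20 → 0 °C; H2O
Reagents that add atoms: none
Why: In this Barbier-type indium allylation the preformed allylindium adds through a cyclic transition state to the aldehyde in its Cornforth (polar Felkin–Anh) arrangement, with C–Br opposed to C=O and attack past H rather than the tertiary alkyl group, which gives the anti bromohydrin with C3 = S.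

Step 15
Reactants: 21 (4S,5R)-2,5-dibromo-6-[(3aR,7aS)-7a-(chloromethyl)-2,2-dimethyl-3a,6,7,7a-tetrahydro-1,3-benzodioxol-5-yl]-6-methylhept-1-en-4-ol
Product: 22 tert-butyl({(4S,5R)-2,5-dibromo-6-[(3aR,7aS)-7a-(chloromethyl)-2,2-dimethyl-3a,6,7,7a-tetrahydro-1,3-benzodioxol-5-yl]-6-methylhept-1-en-4-yl}oxy)dimethylsilane (Heck precursor)
Conditions: TBSOTf, 2,6-lutidine, CH2Cl2, 0 °C
Reagents that add atoms: tert-butyldimethylsilyl trifluoromethanesulfonate, CC(C)(C)[Si](C)(C)OS(=O)(=O)C(F)(F)F
Why: O-Silylation with the triflate caps the hindered secondary alcohol without base strong enough to close the bromohydrin to an epoxide, a closure that would otherwise occur under the basic, silver-containing conditions of step 16.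

Step 16
Reactants: 22 Heck precursor (ring B cyclohexene acetonide with the silylated bromohydrin chain and 2-bromoallyl terminus)
Product: 23 spiro diene: ring A with C1 exocyclic methylene, C3 OTBS, C4 Br and C5 gem-dimethyl, joined at C6 to ring B with a C7=C8 enol ether whose C8–O and C9–O are bridged by CMe2, and C9 bearing CH2Cl (3S,4R,6R,9S)
Conditions: Pd(OAc)2 (10 mol %), PPh3 (25 mol %), Ag2CO3 (1.5 equiv), degassed THF, 65 °C; Et3N-washed silica
Reagents that add atoms: none
Why: PPh3 reduces Pd(OAc)2 to zerovalent palladium, which inserts into the alkenyl C–Br bond; after Ag2CO3 has taken up bromide, the cationic alkenylpalladium binds the ring B alkene, adds across it syn (C1 to C6, palladium to C7) and leaves by syn β-hydride elimination of the C8–H to give the enol acetonide. The closest known reaction type is the intramolecular Heck cyclisation of an alkenyl halide onto a trisubstituted cycloalkene that builds a spiro quaternary carbon and ends in an enol ether. Ring A closes 6-exo-trig, helped by the gem-dimethyl group in the tether, whereas the 7-endo mode would place palladium on a fully substituted carbon. The only new stereocentre, C6, is controlled by the cis-fused dioxolane, whose oxygens and inner methyl group cover one face, so C1 is delivered anti to the allylic C8–O bond, cis to CH2Cl, which is the target's R configuration and also the only face on which palladium finds a syn β-hydrogen. The step must distinguish two C–Br bonds, and the alkenyl bromide reacts with PPh3-ligated zerovalent palladium far faster than the neopentyl-type, β-silyloxy secondary bromide, which for the same steric and inductive reasons should be slow to ionise on the sparingly soluble silver salt in THF. Chain walking is blocked by the quaternary C6 and C9, and loss of the acetal oxygen is disfavoured because it is a poor leaving group.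

Step 17
Reactants: 23 spiro diene with ring B enol acetonide
Product: 25 (3S,4R,6R,9S)-4-bromo-9-(chloromethyl)-3,9-dihydroxy-5,5-dimethyl-1-methylidenespiro[5.5]undecan-8-one (CNP0273087.1), via silyl-protected ketol 24 (not isolated)
Conditions: aq. HF (48 %), MeCN, 0 °C → rt
Reagents that add atoms: water, O
Why: In the acid hydrolysis the enol acetal is protonated at C7 and falls apart to the C8 ketone, the C9 alcohol and acetone much faster than an ordinary acetonide, and HF then cleaves the silyl ether, all in an acidic medium that avoids epoxide closure of either halohydrin and α-ketol rearrangement.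

Compound list
1 | 4-methoxybenzyl alcohol | COc1ccc(CO)cc1 | starting material
2 | (4-methoxycyclohexa-1,4-dien-1-yl)methanol | COC1=CCC(CO)=CC1 | intermediate
3 | [(1R,6R)-4-methoxy-7-oxabicyclo[4.1.0]hept-3-en-1-yl]methanol | COC1=CC[C@]2(CO)O[C@@H]2C1 | intermediate
4 | (1S,6R)-1-(chloromethyl)-4-methoxy-7-oxabicyclo[4.1.0]hept-3-ene | COC1=CC[C@]2(CCl)O[C@@H]2C1 | intermediate
5 | (1S,6R)-1-(chloromethyl)-7-oxabicyclo[4.1.0]heptan-4-one (not isolated) | O=C1CC[C@]2(CCl)O[C@@H]2C1 | intermediate
6 | (4S)-4-(chloromethyl)-4-hydroxycyclohex-2-en-1-one | O=C1C=C[C@](O)(CCl)CC1 | intermediate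
7 | (4S)-4-(chloromethyl)-4-[(triethylsilyl)oxy]cyclohex-2-en-1-one | O=C1C=C[C@](O[Si](CC)(CC)CC)(CCl)CC1 | intermediate
8 | 1-chloro-3-methylbut-2-ene (prenyl chloride) | CC(C)=CCCl | starting material
9 | prenylmagnesium chloride (not isolated) | CC(C)=CC[Mg]Cl | intermediate
10 | (1RS,4S)-4-(chloromethyl)-1-(2-methylbut-3-en-2-yl)-4-[(triethylsilyl)oxy]cyclohex-2-en-1-ol | C=CC(C)(C)C1(O)C=C[C@](O[Si](CC)(CC)CC)(CCl)CC1 | intermediate
11 | (6S)-6-(chloromethyl)-3-(2-methylbut-3-en-2-yl)-6-[(triethylsilyl)oxy]cyclohex-2-en-1-one | C=CC(C)(C)C1=CC(=O)[C@](O[Si](CC)(CC)CC)(CCl)CC1 | intermediate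
12 | (1R,6S)-6-(chloromethyl)-3-(2-methylbut-3-en-2-yl)-6-[(triethylsilyl)oxy]cyclohex-2-en-1-ol | C=CC(C)(C)C1=C[C@@H](O)[C@](O[Si](CC)(CC)CC)(CCl)CC1 | intermediate
13 | (1S,2R)-1-(chloromethyl)-4-(2-methylbut-3-en-2-yl)cyclohex-3-ene-1,2-diol | C=CC(C)(C)C1=C[C@@H](O)[C@](O)(CCl)CC1 | intermediate
14 | (3aR,7aS)-7a-(chloromethyl)-2,2-dimethyl-5-(2-methylbut-3-en-2-yl)-3a,6,7,7a-tetrahydro-1,3-benzodioxole | C=CC(C)(C)C1=C[C@H]2OC(C)(C)O[C@@]2(CCl)CC1 | intermediate
15 | B-alkyl-9-BBN adduct of 14 at the terminal vinyl carbon (not isolated) | C(CB1C2CCCC1CCC2)C(C)(C)C1=C[C@H]2OC(C)(C)O[C@@]2(CCl)CC1 | intermediate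
16 | 3-[(3aR,7aS)-7a-(chloromethyl)-2,2-dimethyl-3a,6,7,7a-tetrahydro-1,3-benzodioxol-5-yl]-3-methylbutan-1-ol | OCCC(C)(C)C1=C[C@H]2OC(C)(C)O[C@@]2(CCl)CC1 | intermediate
17 | 3-[(3aR,7aS)-7a-(chloromethyl)-2,2-dimethyl-3a,6,7,7a-tetrahydro-1,3-benzodioxol-5-yl]-3-methylbutanal | O=CCC(C)(C)C1=C[C@H]2OC(C)(C)O[C@@]2(CCl)CC1 | intermediate
18 | (2R)-2-bromo-3-[(3aR,7aS)-7a-(chloromethyl)-2,2-dimethyl-3a,6,7,7a-tetrahydro-1,3-benzodioxol-5-yl]-3-methylbutanal | O=C[C@H](Br)C(C)(C)C1=C[C@H]2OC(C)(C)O[C@@]2(CCl)CC1 | intermediate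
19 | 2,3-dibromopropene | C=C(Br)CBr | starting material
20 | (2-bromoallyl)indium dibromide (not isolated) | C=C(Br)C[In](Br)Br | intermediate
21 | (4S,5R)-2,5-dibromo-6-[(3aR,7aS)-7a-(chloromethyl)-2,2-dimethyl-3a,6,7,7a-tetrahydro-1,3-benzodioxol-5-yl]-6-methylhept-1-en-4-ol | C=C(Br)C[C@H](O)[C@H](Br)C(C)(C)C1=C[C@H]2OC(C)(C)O[C@@]2(CCl)CC1 | intermediate
22 | TBS ether of 21 (Heck precursor) | C=C(Br)C[C@H](O[Si](C)(C)C(C)(C)C)[C@H](Br)C(C)(C)C1=C[C@H]2OC(C)(C)O[C@@]2(CCl)CC1 | intermediate
23 | spiro diene with ring B enol acetonide (3S,4R,6R,9S) | C=C1C[C@H](O[Si](C)(C)C(C)(C)C)[C@H](Br)C(C)(C)[C@@]12CC[C@]3(CCl)OC(C)(C)OC3=C2 | intermediate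
24 | (3S,4R,6R,9S)-4-bromo-3-[(tert-butyldimethylsilyl)oxy]-9-(chloromethyl)-9-hydroxy-5,5-dimethyl-1-methylidenespiro[5.5]undecan-8-one (not isolated) | C=C1C[C@H](O[Si](C)(C)C(C)(C)C)[C@H](Br)C(C)(C)[C@@]12CC[C@@](O)(CCl)C(=O)C2 | intermediate
25 | (3S,4R,6R,9S)-4-bromo-9-(chloromethyl)-3,9-dihydroxy-5,5-dimethyl-1-methylidenespiro[5.5]undecan-8-one | C=C1C[C@H](O)[C@H](Br)C(C)(C)[C@@]12CC[C@@](O)(CCl)C(=O)C2 | target

Total step count: 17. Longest linear sequence: 17 steps (from 1; compounds 8 and 19 enter as purchased).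

Steps most likely to fail

Step 16. Migratory insertion at an alkene carbon that already has a quaternary neighbour may be too slow, so that the alkenylpalladium is lost by reduction. Face selectivity may erode, or the silver salt may ionise the secondary bromide.
Fallback: a reductive Heck (conjugate) cyclisation onto an enone, which needs neither a β-hydrogen nor silver. It sets out from 22.
- Aqueous AcOH removes the acetonide and gives the diol F1.
- MnO2 oxidises the allylic alcohol to the α-hydroxy enone F2.
- Pd(OAc)2, PPh3 and HCO2Na in DMF close the same C1–C6 bond by 6-exo carbopalladation of the enone, and formate reduces the palladium enolate.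

The product is 24, where the route is rejoined for the HF treatment of step 17.

Step 13. Enamine formation from the β-quaternary aldehyde may be slow. Over-bromination and epimerisation of the product through its own enamine may also occur.
Fallback: auxiliary-controlled bromination, setting out from 17.
- Pinnick oxidation (NaClO2, NaH2PO4, 2-methylbut-2-ene) gives the acid F3.
- DCC/DMAP coupling with (R)-4-benzyl-1,3-oxazolidin-2-one gives the imide F4.
- Bu2BOTf/iPr2NEt, then NBS at −78 °C, brominates the chelated boron enolate on the face away from the benzyl group and gives the (2R)-bromo imide F5.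
- LiBH4 releases the bromo alcohol F6.
- Dess–Martin oxidation returns to the route at 18.

Step 14. The β-bromo organoindium may collapse to allene before it adds. Electron transfer to the α-bromo aldehyde may strip the bromine, or the preference between the two aldehyde faces may be weak.
Fallback: a metal-free-of-reductant, open-transition-state allylation, setting out from 19 and 18.
- Bu3SnLi (from Bu3SnH and LiN(iPr)2) converts 19 into tributyl(2-bromoallyl)stannane F7.
- BF3·OEt2 in CH2Cl2 at −78 °C adds F7 to 18 under polar Felkin–Anh control.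

After a KF work-up this returns to the route at 21.

Further compounds
F1 | step 16 | (1S,2R)-1-(chloromethyl)-4-{(3R,4S)-3,6-dibromo-4-[(tert-butyldimethylsilyl)oxy]-2-methylhept-6-en-2-yl}cyclohex-3-ene-1,2-diol | C=C(Br)C[C@H](O[Si](C)(C)C(C)(C)C)[C@H](Br)C(C)(C)C1=C[C@@H](O)[C@](O)(CCl)CC1
F2 | step 16 | (6S)-6-(chloromethyl)-3-{(3R,4S)-3,6-dibromo-4-[(tert-butyldimethylsilyl)oxy]-2-methylhept-6-en-2-yl}-6-hydroxycyclohex-2-en-1-one | C=C(Br)C[C@H](O[Si](C)(C)C(C)(C)C)[C@H](Br)C(C)(C)C1=CC(=O)[C@](O)(CCl)CC1
F3 | step 13 | 3-[(3aR,7aS)-7a-(chloromethyl)-2,2-dimethyl-3a,6,7,7a-tetrahydro-1,3-benzodioxol-5-yl]-3-methylbutanoic acid | OC(=O)CC(C)(C)C1=C[C@H]2OC(C)(C)O[C@@]2(CCl)CC1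
F4 | step 13 | (4R)-4-benzyl-3-acyl-1,3-oxazolidin-2-one of acid F3 | O=C(CC(C)(C)C1=C[C@H]2OC(C)(C)O[C@@]2(CCl)CC1)N1[C@H](Cc2ccccc2)COC1=O
F5 | step 13 | (4R)-4-benzyl-3-[(2R)-2-bromoacyl]-1,3-oxazolidin-2-one derived from F4 | O=C([C@H](Br)C(C)(C)C1=C[C@H]2OC(C)(C)O[C@@]2(CCl)CC1)N1[C@H](Cc2ccccc2)COC1=O
F6 | step 13 | (2R)-2-bromo-3-[(3aR,7aS)-7a-(chloromethyl)-2,2-dimethyl-3a,6,7,7a-tetrahydro-1,3-benzodioxol-5-yl]-3-methylbutan-1-ol | OC[C@H](Br)C(C)(C)C1=C[C@H]2OC(C)(C)O[C@@]2(CCl)CC1
F7 | step 14 | tributyl(2-bromoprop-2-en-1-yl)stannane | C=C(Br)C[Sn](CCCC)(CCCC)CCCC
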